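**Assumption:** The target SMILES contains no stereocenters. It is an achiral 3-aryl-2H-chromene (isoflav-3-ene), so "single enantiomer" has no content and no stereochemistry needs to be set or preserved.

## Retrosynthetic overview
1. Target ← tri-O-benzyl 3-aryl-2H-chromene by global debenzylation, the last step.
2. The pyran ring and the C3=C4 alkene are formed together, last, by an intramolecular McMurry coupling of an aryloxy-ketone/aldehyde. This replaces the usual isoflavone-reduction or 3-bromochromene/Suzuki disconnections.
3. The keto-aldehyde comes from 2,4,6-trihydroxybenzaldehyde by C-prenylation, 4-O-benzylation, and phenacylation of the less hindered chelated OH. The prenyl-flanked OH is then methylated. The phenacyl partner is 2-bromo-2',4'-bis(benzyloxy)acetophenone, made from resacetophenone.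
4. Both aromatic rings are present from the start. The only ring formed in the route is the pyran, built in the McMurry step.

## Route

**Step 1**
Reactants: 1 (2,4,6-trihydroxybenzaldehyde); 2 (prenyl bromide)
Product: 3 (2,4,6-trihydroxy-3-(3-methylbut-2-en-1-yl)benzaldehyde)
Conditions: 2 (1.0 equiv), KOH (aq.), MeOH, 0 °C → rt
Reagents that add atoms: 2, prenyl bromide, CC(C)=CCBr
Why: Phenolate C-alkylation of an acylphloroglucinol-type ring occurs at the carbon flanked by two OH groups. C3 and C5 are equivalent by symmetry, so only one mono-C-prenyl regioisomer exists. No stereocenter is formed.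

**Step 2**
Reactants: 3; benzyl bromide
Product: 4 (4-(benzyloxy)-2,6-dihydroxy-3-(3-methylbut-2-en-1-yl)benzaldehyde)
Conditions: BnBr (1.05 equiv), NaHCO3, KI (cat.), MeCN, 60 °C
Reagents that add atoms: benzyl bromide, BrCc1ccccc1
Why: The 4-OH is the most acidic and is the only OH not chelated to the CHO, so it is selectively O-benzylated (Williamson ether synthesis). The 2- and 6-OH groups stay free.

**Step 3**
Reactants: 5 (2',4'-dihydroxyacetophenone, resacetophenone); benzyl bromide
Product: 6 (1-(2,4-bis(benzyloxy)phenyl)ethan-1-one)
Conditions: BnBr (2.5 equiv), K2CO3, acetone, reflux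
Reagents that add atoms: benzyl bromide, BrCc1ccccc1
Why: Double Williamson O-benzylation of both phenols.

**Step 4**
Reactants: 6
Product: 7 (2-bromo-1-(2,4-bis(benzyloxy)phenyl)ethan-1-one)
Conditions: CuBr2 (2 equiv), EtOAc/CHCl3 1:1, reflux
Reagents that add atoms: copper(II) bromide, [Cu+2].[Br-].[Br-]
Why: CuBr2 α-brominates aryl methyl ketones without brominating the electron-rich arene (King–Ostrum bromination). It does not touch the benzyl ethers.

**Step 5**
Reactants: 4; 7
Product: 8 (2-[2-(2,4-bis(benzyloxy)phenyl)-2-oxoethoxy]-type aryl ether: 4-(benzyloxy)-2-hydroxy-6-[2-(2,4-bis(benzyloxy)phenyl)-2-oxoethoxy]-3-(3-methylbut-2-en-1-yl)benzaldehyde)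
Conditions: K2CO3 (1.1 equiv), KI (cat.), acetone, 45 °C
Reagents that add atoms: none beyond the coupling partner 7
Why: The bulky phenacyl bromide alkylates the unhindered chelated 6-OH in preference to the 2-OH flanked by prenyl (Williamson ether synthesis). The mild base and low temperature avoid Rap–Stoermer benzofuran closure onto the electron-rich, hindered CHO.

**Step 6**
Reactants: 8; methyl iodide
Product: 9 (4-(benzyloxy)-2-[2-(2,4-bis(benzyloxy)phenyl)-2-oxoethoxy]-6-methoxy-5-(3-methylbut-2-en-1-yl)benzaldehyde)
Conditions: MeI (5 equiv), K2CO3, acetone, 40 °C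
Reagents that add atoms: methyl iodide, CI
Why: The last free phenol, chelated and prenyl-flanked, is O-methylated to give the 5-OMe of the target (Williamson ether synthesis). This gives the keto-aldehyde cyclization precursor.

**Step 7**
Reactants: 9
Product: 10 (5-methoxy-7-(benzyloxy)-3-[2,4-bis(benzyloxy)phenyl]-6-(3-methylbut-2-en-1-yl)-2H-chromene)
Conditions: TiCl4, Zn dust, pyridine (cat.), THF, 0 °C → reflux; 9 added slowly (syringe pump, about 3 h)
Reagents that add atoms: none
Why: Intramolecular McMurry coupling. Low-valent Ti pinacol-couples the aldehyde and the aryl ketone, then deoxygenates to the alkene. Ring closure can only give the endocyclic C3=C4 bond of the 2H-chromene, so there is no E/Z issue and no stereocenter. The prenyl alkene, aryl ethers and OMe survive, and slow addition favors cyclization over dimerization.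

**Step 8**
Reactants: 10
Product: 11 (dehydroglyasperin C)
Conditions: BCl3 (5 equiv), pentamethylbenzene (scavenger), CH2Cl2, −78 °C, 1 h; then MeOH, aq. NaHCO3
Reagents that add atoms: none (the benzyl groups are transferred to the scavenger)
Why: BCl3 with a cation scavenger debenzylates aryl benzyl ethers at low temperature and leaves the trisubstituted prenyl alkene, the aryl methyl ether and the styrenic chromene alkene intact. The benzyl cations are trapped by pentamethylbenzene, and H2/Pd is avoided because it would reduce the prenyl group and the chromene alkene.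

## Compound list
1 | 2,4,6-trihydroxybenzaldehyde | O=Cc1c(O)cc(O)cc1O | starting material
2 | prenyl bromide (1-bromo-3-methylbut-2-ene) | CC(C)=CCBr | starting material
3 | 2,4,6-trihydroxy-3-prenylbenzaldehyde | O=Cc1c(O)cc(O)c(CC=C(C)C)c1O | intermediate
4 | 4-(benzyloxy)-2,6-dihydroxy-3-prenylbenzaldehyde | O=Cc1c(O)cc(OCc2ccccc2)c(CC=C(C)C)c1O | intermediate
5 | 2',4'-dihydroxyacetophenone | CC(=O)c1ccc(O)cc1O | starting material
6 | 2',4'-bis(benzyloxy)acetophenone | CC(=O)c1ccc(OCc2ccccc2)cc1OCc1ccccc1 | intermediate
7 | 2-bromo-1-[2,4-bis(benzyloxy)phenyl]ethanone | BrCC(=O)c1ccc(OCc2ccccc2)cc1OCc1ccccc1 | intermediate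
8 | phenacyl ether aldehyde (2-OH free, 6-O-phenacyl, 4-OBn, 3-prenyl) | O=Cc1c(O)c(CC=C(C)C)c(OCc2ccccc2)cc1OCC(=O)c1ccc(OCc2ccccc2)cc1OCc1ccccc1 | intermediate
9 | keto-aldehyde (2-OMe analogue of 8) | O=Cc1c(OC)c(CC=C(C)C)c(OCc2ccccc2)cc1OCC(=O)c1ccc(OCc2ccccc2)cc1OCc1ccccc1 | intermediate
10 | tri-O-benzyl dehydroglyasperin C | COc1c2c(cc(OCc3ccccc3)c1CC=C(C)C)OCC(c1ccc(OCc3ccccc3)cc1OCc1ccccc1)=C2 | intermediate
11 | dehydroglyasperin C | COc1c2c(cc(O)c1CC=C(C)C)OCC(c1ccc(O)cc1O)=C2 | target

## Totals
Total steps: 8 (two convergent branches: steps 3–4 make 7, and steps 1–2 make 4).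
Longest linear sequence: 6 steps (1 → 3 → 4 → 8 → 9 → 10 → 11).

## Three steps most likely to fail
1. **Step 7 (McMurry).** The α-aryloxy ketone may undergo reductive C–O cleavage, and TiCl4 may strip ortho-benzyl ethers by chelation.
   Fallback (different disconnection): build 3-bromo-2H-chromene by RCM of the o-vinylaryl 2-bromoallyl ether from the same A-ring phenol, then Suzuki-couple it with 2,4-bis(benzyloxy)phenylboronic acid.
2. **Step 5 (regioselective phenacylation).** The 2-OH and 6-OH differ only by steric hindrance, and base can induce Rap–Stoermer cyclization.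
   Fallback (reordered strategy): start from symmetric 4-O-prenyl-2,4,6-trihydroxybenzaldehyde, so mono-phenacylation and methylation have no regiochemical ambiguity. Then install the C-prenyl by ortho-Claisen of the 4-O-prenyl ether, which should prefer the position next to the smaller OMe.
3. **Step 8 (global debenzylation).** BCl3 may cleave the peri OMe, or the acid-labile 2H-chromene or prenyl group may be damaged.
   Fallback (different protecting-group strategy): repeat the route with allyl ethers in place of benzyl ethers, and remove them at the end with Pd(PPh3)4/K2CO3/MeOH, which is non-acidic.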